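The ratio I carried was the peak of dissolved target over the substrate charged. In the north-west run, target less crystals peaked at 2.12 mM at 40.0 min, a single reading with its scatter. For the new flask this gave a crystal threshold, the fraction of the charge that must be target before crystals appear, of 10.6%, against 5.30% in the north-west run.

the same everywhere: gas phase 1.1 mM (held)

| run | substrate | remark | time |
|---|---|---|---|
| north-east | 10 mM | run made earlier |  |
| north-west | 40 mM | run made earlier |  |
| flask | 20 mM |  | 80 min |

- north-east (time / min: target / %, crystals / %): 5.00: 3.1, 0.9; 15.0: 4.7, 1.5; 25.0: 5.4, 1.3; 40.0: 7.3, 0.3; 60.0: 7.7, 0; 80.0: 11.8, 0; 90.0: 12.1, 1.6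
- north-west (time / min: target / %, crystals / %): 5.00: 3.0, 1.0; 15.0: 5.0, 1.5; 25.0: 4.6, 1.1; 40.0: 7.4, 2.1; 60.0: 13.2, 9.0; 80.0: 16.0, 13.6; 90.0: 18.6, 15.6

(standard deviation of a reading: 1 percentage point)

- amounts and yields of target count crystals too
- given per volume of solution although it is solid: crystals
- at the start none of the gas phase is in solution

- how much target and crystals together there is at 80 min, in percent of the substrate charged
- concentration of dissolved gas in solution at 80 min, in percent of saturation

I went to the yield by two ways. The north-east and north-west runs began alike in fractions, 3.1% and 3.0% at 5.00 min, but at 80.0 min they read 11.8% and 16.0%, so they parted by 4.2 percentage points. My first answer was the north-east reading of 11.8% at 80.0 min, taken over as a fraction of the charge since the two runs still read alike at 40.0 min, 7.3% and 7.4%; it stood above 10.6%, so I put it back in and went round again. Interpolated between its readings, and so carrying their scatter, the north-east run crossed that fraction near 74.1 min, later than the north-west run, which already read 2.1% of crystals at 40.0 min. That left crystals about 5.90 min in the new flask by my reckoning, so I set the north-west figure aside and stayed near 11.8%, which is lower than the forecast's figure. The forecast gave 12.5% (10.5% to 15.5%) and 95% of saturation (82% to 99.5%), saying “Crystals therefore come late and help only slightly”.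

The flask gave 12.3% at 80 min, with dissolved gas at 96.6% of saturation.

    gas phase ⇌ dissolved gas, rate k1*(csat - [dissolved gas]) (kL = 1.60 min⁻¹)
    substrate + dissolved gas → target (k = 8.10 M⁻¹ min⁻¹)
    dissolved gas + target → over-reacted product (k = 5.20 M⁻¹ min⁻¹)
    crystals ⇌ target, rate k4*(cs4 - [target]) while solid is left; crystals form when [target] > cs4 (solubility = 1.80 mM, k = 3.40 min⁻¹)
    substrate ⇌ dormant form (K = 1.70, k = 0.360 min⁻¹)
    target ⇌ isomer of the product (K = 0.900, k = 0.0450 min⁻¹)

In this flask, target with crystals less the threshold gave 1.7 points of crystals, where 3.28% stood. In the neighbour flask with 80 mM of substrate, the threshold fell to 2.65% and the same subtraction gave 15 points, where 15.6% stood. The flask had not come to rest at 80 min, holding substrate 28.4%, dormant form 49.0% and over-reacted product 2.86%. At 800 min these stood at 2.81%, 4.84% and 39.4%, crystals had reached 35.9%, and target with crystals came to 44.9%.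

The runs stem from a simulated flask with constants of no real substance, noise included.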